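The earlier runs and the new flask were generated by integration from invented constants; scatter was added.

At 25 min, the time we read the north-east flask, target has stood level for several readings, and the question is what that level means.

common to all: free enzyme 7.2 µM

|  | starting material | temperature | remark | time |
|---|---|---|---|---|
| north-east | 0.072 M | 37 °C | the very flask that is asked about, followed so far |  |
| north-west | 0.048 M | 43 °C | run made earlier |  |
| flask | 0.072 M | 37 °C |  | 25 min |

- north-east (time / min: target / %): 4.00: 52; 8.00: 42; 12.0: 39; 15.0: 42; 20.0: 42; 25.0: 40
- north-west (time / min: target / %): 0.200: 56; 0.333: 69; 0.500: 79; 0.833: 78; 1.50: 67; 2.50: 61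

(scatter of a reading: 1.5 percentage points)

- target, in percent of the starting material first charged, at 25 min
- which option adds most target ("none" when 2 percentage points or less is all one gets) (Tuesday's / Thursday's / Saturday's / Monday's / none)
- target present, with what was taken out counted in, in percent of the starting material first charged, after Tuesday's
- target present, with what was taken out counted in, in percent of the starting material first charged, after Monday's

- Tuesday's: at 25 min add free enzyme, 100% of the amount charged, then wait 50 min
- Thursday's: at 25 min take out 90% of the target then present, then wait 50 min
- Saturday's: at 25 min raise the temperature by 15 K, then wait 50 min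
- Monday's: change nothing and wait 50 min more

- removed target is counted in
- additions bring no volume worth counting

Take rates first. Between its first two readings the north-east flask loses 0.0250 min⁻¹ of the charge as target. From the second reading to the last it loses 0.00118 min⁻¹, slower by a factor 21.2, a drift within the scatter. The hotter north-west flask falls at 0.165 min⁻¹ after its peak, faster.

Two things can slow such a fall: free enzyme being lost, or a way back that catches up with the way forward. These readings do not separate them cleanly, so we commit to the second as our bet. The level is then a split, with free enzyme still working both ways. Its measure is the balance ratio (the equilibrium constant), what is not target over target on the level, with 1 as the symmetric case of an even split. The mean level 41.0% gives 1.44.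

So we expect 41.0% now and after Monday's, and the same after Tuesday's, since more enzyme reaches the same split sooner. Thursday's removal lets the remainder split anew, which gains 22 percentage points. For Saturday's these runs show no level at the raised temperature. As a rough yardstick we take the north-west flask's last reading, made at 43 °C, which stands 20 points above our level, less than Thursday's gain, so we name Thursday's.

The forecast, reading the level as “enzyme death”, differs from us: 41% now, 20% after Tuesday's, 41% after Monday's, and best none. The flask gives 41.7% now, 41.7% after Tuesday's, 41.7% after Monday's, and best Thursday's, which adds 22 points, while Saturday's adds 7.8 points.

    free enzyme → unfolded enzyme (k = 3.80 × 10⁻⁴ s⁻¹, Ea = 238 kJ mol⁻¹)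
    starting material + free enzyme → target + free enzyme, rate k2*[starting material]*[free enzyme]/(1 + ([starting material]/Km2) + ([target]/Kp2)) (30.0 mM, 26.0 mM, k = 22000 L mol⁻¹ s⁻¹, Ea = 33.0 kJ mol⁻¹)
    free enzyme → spent catalyst (k = 7.90 × 10⁻⁶ s⁻¹, Ea = 108 kJ mol⁻¹)
    target + free enzyme ⇌ isomer of the product + free enzyme, rate k4*[free enzyme]*[target] forward; the back reaction follows from the equilibrium constant (K = 1.40, k = 810 L mol⁻¹ s⁻¹, Ea = 42.0 kJ mol⁻¹, ΔH = −38.0 kJ mol⁻¹)
    (constants at 37 °C)

In this flask at 25.0 min, the half-life of target by the forward step to isomer of the product is 3.5 min, short against the 25 min elapsed. Free enzyme still stands at 55.9% of its charge, and isomer of the product over target is 1.40. The north-west flask, left to the same time, holds 48.7% target, a ratio of 1.05.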